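The ratio I follow is lost over kept: the part of the charge missing from target plus isomer of the product, divided by the part found in them, the inverse of a selectivity factor.

in all of them: enzyme 0.01 mol% (in portions, 3)
- Sunday's: substrate 0.10 M; run made earlier; portions every 8.0 min
- Saturday's: substrate 0.15 M; run made earlier; portions every 8.0 min
- flask: substrate 0.20 M; the portions of enzyme follow each other after 8.0 min, the first at the start; time 15 d

| run | time / d | target / % | isomer of the product / % |
|---|---|---|---|
| Sunday's | 1.25 | 3.7 | 57.9 |
| Sunday's | 2.50 | 3.9 | 57.6 |
| Sunday's | 4.00 | 3.4 | 57.2 |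
| Sunday's | 5.00 | 4.3 | 57.8 |
| Sunday's | 6.00 | 3.9 | 57.3 |
| Sunday's | 8.00 | 3.4 | 57.7 |
| Sunday's | 10.0 | 3.8 | 57.4 |
| Saturday's | 0.500 | 4.3 | 49.5 |
| Saturday's | 1.25 | 2.9 | 51.0 |
| Saturday's | 2.50 | 3.7 | 50.4 |
| Saturday's | 4.00 | 3.8 | 50.5 |
| Saturday's | 5.00 | 3.7 | 50.5 |
| Saturday's | 8.00 | 3.1 | 50.7 |
| Saturday's | 10.0 | 3.1 | 50.5 |

(scatter of a reading: 0.3 percentage points)

1. how much target there is at 15 d, in percent of the substrate charged
2. how much isomer of the product there is at 15 d, in percent of the substrate charged

The sum of target and isomer of the product stays level in both runs, given a scatter of 0.3 percentage points on each reading, so I read each sum as a plateau and place 15 d on one. The split within that sum is not level from the first reading: Saturday's run reads 4.3% target and 49.5% isomer of the product at 0.500 d, and 3.8% and 50.5% at 4.00 d. Sunday's run keeps 61.3%, a ratio of 0.631. Saturday's run keeps 54.0%, a higher ratio of 0.853.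

The loading never varied, so it is my assumption that the ratio follows a power of substrate concentration over enzyme loading. The loss exponent, the slope of the logarithm of the ratio against the logarithm of that quotient, reads 0.746. For the new flask this gives a ratio of 1.06, just past the crossing where lost equals kept, so it keeps 48.6%. Target makes up 6.32% of what the two runs keep, so I expect 3.07% target and 45.5% isomer of the product.

The forecast, which calls “the extrapolation is the main uncertainty”, gives 3.3% target (2.7% to 3.9%) and 45% isomer of the product (42% to 48%).

The flask gives 3.04% target and 45.6% isomer of the product.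

    substrate + enzyme → target + enzyme, rate k1*[substrate]*[enzyme]/(1 + ([substrate]/Km1) + ([target]/Kp1)) (4.50 mM, 42.0 mM, k = 15000 M⁻¹ min⁻¹)
    substrate + enzyme → spent catalyst (k = 0.0480 M⁻¹ min⁻¹)
    target + enzyme ⇌ isomer of the product + enzyme, rate k3*[enzyme]*[target] forward; the back reaction follows from the equilibrium constant (K = 15.0, k = 570 M⁻¹ min⁻¹)
    2 substrate → homo dimer (k = 0.0650 M⁻¹ min⁻¹)

That is a ratio of 1.06, against my 1.06. The lost part of this flask stands as homo dimer, 51.3% of the charge at 15.0 d, with substrate at 0%. Now I take the neighbour flask with 0.017 mol% of enzyme: the exponent 0.746 gives it a ratio of 0.712, hence 58.4% kept, and that neighbour holds 3.57% target and 53.6% isomer of the product.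

The earlier runs and the new flask were computed with made-up constants; the scatter is artificial.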